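**Retrosynthetic overview**
- The target is a cis-fused hydroazulene (C8a-methyl and C3a-H cis). The aryl ester, the acetate and the free hydroxyls are installed last on a bicyclic enone; the C2/C3 cis-diol comes from OsO4 on the convex face and the C4 carbinol from Luche reduction.
- The seven-membered ring is closed by ring-closing metathesis (C5=C6); the C7–C8 bond comes from a reagent-controlled methallylboration and the C4–C5 bond from a vinyl addition.
- The two carbonyl carbons (C4, C8) are unveiled as a cis-1,2-dialdehyde by glycol cleavage of a cyclobutane-1,2-diol.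
- The cyclobutane comes from a proposed enantioselective [2+2] photocycloaddition of 3-methylcyclopent-2-enone with vinylene carbonate, which sets C8a and C3a; the isopropyl group enters by enol triflate/Negishi coupling.
- Ring order: five-membered ring (from the enone), temporary cyclobutane, then seven-membered ring.

Assumption: atom labels C1–C8a follow the target's hydroazulene numbering in every intermediate, and the (S)-prolinol-derived Lewis acid of step 1 is taken to give the enantiomer drawn for compound 3 (the mirror-image catalyst would be used otherwise).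

**Step 1**
Reactants: 1 3-methylcyclopent-2-en-1-one; 2 vinylene carbonate (1,3-dioxol-2-one)
Product: 3 (1S,2R,6S,7R)-1-methyl-3,5-dioxatricyclo[5.3.0.0^2,6]decane-4,8-dione (cis-anti-cis keto carbonate, exo carbonate drawn; C8a-methyl and C3a-H cis)
Conditions: 2 (10 equiv), AlBr3-activated oxazaborolidine from (S)-α,α-bis(3,5-dimethylphenyl)prolinol and 2,4,6-trifluorophenylboronic acid (50 mol%), CH2Cl2, −75 °C, hν 366 nm
Reagents that add atoms: none
Why: Proposed new method: the chiral Lewis acid binds the enone carbonyl, red-shifts its absorption so that only the bound enone is excited at 366 nm, and shields one face of the triplet enone, so the alkene bonds to C8a from the open face and the 1,4-diradical closes to the cis-fused cyclobutane, setting the quaternary C8a and C3a–H centres together (C4/C8 configuration is irrelevant because both carbons become carbonyls later); the closest known reaction type is the chiral-Lewis-acid-catalysed enone–alkene [2+2] photocycloaddition of cyclohexenones with simple alkenes, which has not been shown for 3-methylcyclopentenone or for a 1,2-dioxygenated alkene such as vinylene carbonate.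

**Step 2**
Reactants: 3 keto carbonate
Product: 4 (1S,2R,6S,7R)-1-methyl-4-oxo-3,5-dioxatricyclo[5.3.0.0^2,6]dec-8-en-8-yl trifluoromethanesulfonate (C3 enol triflate, C2=C3)
Conditions: KN(SiMe3)2, THF, −78 °C; then PhNTf2, −78 → 0 °C
Reagents that add atoms: N-phenylbis(trifluoromethanesulfonimide), FC(F)(F)S(=O)(=O)N(c1ccccc1)S(=O)(=O)C(F)(F)F
Why: Kinetic enolate formation and O-triflation (enol triflate synthesis) occur only toward the C2 methylene because the other α-carbon (C3a) is a strained cyclobutane ring-fusion methine, and no stereocentre is touched.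

**Step 3**
Reactants: 4 enol triflate
Product: 5 (1S,2R,6S,7R)-1-methyl-8-(propan-2-yl)-3,5-dioxatricyclo[5.3.0.0^2,6]dec-8-en-4-one (C3-isopropyl cyclopentene carbonate)
Conditions: iPrZnBr (2 equiv), Pd(dppf)Cl2 (5 mol%), LiCl, THF, 50 °C
Reagents that add atoms: isopropylzinc bromide, CC(C)[Zn]Br
Why: Negishi coupling of the alkenyl triflate with a secondary alkylzinc, where the wide-bite-angle dppf ligand favours reductive elimination over β-hydride elimination so the isopropyl group is transferred unrearranged and the carbonate is inert to the organozinc.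

**Step 4**
Reactants: 5 cyclopentene carbonate
Product: 6 (1R,5S,6R,7S)-5-methyl-2-(propan-2-yl)bicyclo[3.2.0]hept-2-ene-6,7-diol (cis-cyclobutane-1,2-diol)
Conditions: K2CO3, MeOH, 0 °C → rt
Reagents that add atoms: none
Why: Base-catalysed methanolysis (transesterification) of the cyclic carbonate frees the cis-diol without affecting the alkene or the C3a/C8a centres.

**Step 5**
Reactants: 6 cyclobutanediol
Product: 7 (1S,2R)-1-methyl-3-(propan-2-yl)cyclopent-3-ene-1,2-dicarbaldehyde (cis-dialdehyde; C8 aldehyde on the quaternary carbon, C4 aldehyde on C3a)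
Conditions: NaIO4 on wet silica gel, CH2Cl2, rt; filtered and used at once
Reagents that add atoms: none
Why: Periodate glycol cleavage of the cis-1,2-diol, helped by release of cyclobutane strain, opens the C4–C8 bond under neutral conditions and leaves the cis relationship at C3a/C8a intact.

**Step 6**
Reactants: 7 cis-dialdehyde
Product: 8 (3aR,6aS)-3-ethenyl-6a-methyl-4-(propan-2-yl)-3,3a,6,6a-tetrahydro-1H-cyclopenta[c]furan-1-ol (lactol; C4 vinyl carbinol closed onto the C8 aldehyde; mixture at both acetal-ring carbinol carbons)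
Conditions: CH2=CHMgBr (1.1 equiv), CeCl3, THF, −78 °C; aq. NH4Cl
Reagents that add atoms: vinylmagnesium bromide, C=C[Mg]Br
Why: Organocerium-modified Grignard addition goes to the less hindered C4 aldehyde, the resulting alkoxide closes onto the neopentyl C8 aldehyde as a lactol that blocks a second addition, and the low basicity avoids enolisation at C3a; the C4 configuration is not controlled because it is erased in step 9.

**Step 7**
Reactants: 8 lactol
Product: 9 (1S)-1-[(1S,2R)-2-(1-hydroxyprop-2-en-1-yl)-1-methyl-3-(propan-2-yl)cyclopent-3-en-1-yl]-3-methylbut-3-en-1-ol (diene diol; 8S set, C4 epimers)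
Conditions: (−)-Ipc2BOMe, 2-methylallylmagnesium chloride, Et2O, −78 °C → rt (3 equiv of borane); then 8, −78 °C → rt; NaOH, H2O2
Reagents that add atoms: 2-methylallylmagnesium chloride, CC(=C)C[Mg]Cl, delivered as (−)-B-(2-methylallyl)diisopinocampheylborane, CC(=C)CB([C@@H]1C[C@@H]2C[C@H]([C@H]1C)C2(C)C)[C@@H]1C[C@@H]2C[C@H]([C@H]1C)C2(C)C
Why: Brown allylboration of the open hydroxy-aldehyde form of the lactol through a chair Zimmerman–Traxler transition state, in which the (+)-α-pinene-derived borane attacks the Si face of the C8 aldehyde and sets the 8S carbinol under reagent control.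

**Step 8**
Reactants: 9 diene diol
Product: 10 (3aR,8S,8aS)-6,8a-dimethyl-3-(propan-2-yl)-1,3a,4,7,8,8a-hexahydroazulene-4,8-diol (cis-fused; C4 epimers)
Conditions: second-generation Grubbs catalyst RuCl2(=CHPh)(PCy3)(H2IMes) (5 mol%), CH2Cl2 (5 mM), 40 °C
Reagents that add atoms: none
Why: Ring-closing metathesis starts at the vinyl carbinol and closes onto the 1,1-disubstituted alkene to give the trisubstituted C5=C6 bond of the seven-membered ring, while the trisubstituted cyclopentene is inert and the cis side chains pre-organise the closure.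

**Step 9**
Reactants: 10 hydroazulene diol
Product: 11 (3aR,8S,8aS)-8-hydroxy-6,8a-dimethyl-3-(propan-2-yl)-3a,7,8,8a-tetrahydroazulen-4(1H)-one
Conditions: MnO2 (activated, excess), CH2Cl2, rt
Reagents that add atoms: none
Why: Chemoselective allylic oxidation with MnO2 converts both C4 epimers into one enone and leaves the non-allylic C8 hydroxyl untouched.

**Step 10**
Reactants: 11 hydroxy enone
Product: 12 (3aR,8S,8aS)-6,8a-dimethyl-3-(propan-2-yl)-8-[(triethylsilyl)oxy]-3a,7,8,8a-tetrahydroazulen-4(1H)-one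
Conditions: Et3SiCl, imidazole, DMAP (cat.), DMF, rt
Reagents that add atoms: chlorotriethylsilane, CC[Si](Cl)(CC)CC
Why: Silyl ether formation with the chloride and imidazole protects the C8 hydroxyl without the silyl triflate conditions that would convert the enolisable ketone into a silyl enol ether.

**Step 11**
Reactants: 12 silyloxy enone
Product: 13 (2S,3R,3aS,8S,8aS)-2,3-dihydroxy-6,8a-dimethyl-3-(propan-2-yl)-8-[(triethylsilyl)oxy]-2,3,3a,7,8,8a-hexahydroazulen-4(1H)-one
Conditions: OsO4 (5 mol%), NMO, acetone/H2O, rt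
Reagents that add atoms: osmium tetroxide (catalytic oxygen carrier), O=[Os](=O)(=O)=O; N-methylmorpholine N-oxide, C[N+]1([O-])CCOCC1; water, O
Why: Upjohn dihydroxylation attacks only the electron-rich C2=C3 bond (the enone alkene is deactivated) from the convex face of the cis-fused bicycle, cis to the C8a-methyl and C3a-H, which sets 2S and 3R with the isopropyl group on the concave face.

**Step 12**
Reactants: 13 diol
Product: 14 (2S,3R,3aS,8S,8aS)-3-hydroxy-6,8a-dimethyl-4-oxo-3-(propan-2-yl)-8-[(triethylsilyl)oxy]-1,2,3,3a,4,7,8,8a-octahydroazulen-2-yl acetate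
Conditions: Ac2O, pyridine, DMAP (cat.), CH2Cl2, 0 °C → rt
Reagents that add atoms: acetic anhydride, CC(=O)OC(C)=O
Why: DMAP-catalysed acetylation takes the secondary C2 hydroxyl only, because the tertiary C3 hydroxyl is unreactive and C8 is silylated.

**Step 13**
Reactants: 14 keto acetate
Product: 15 (2S,3R,3aR,4S,8S,8aS)-3,4-dihydroxy-6,8a-dimethyl-3-(propan-2-yl)-8-[(triethylsilyl)oxy]-1,2,3,3a,4,7,8,8a-octahydroazulen-2-yl acetate
Conditions: NaBH4, CeCl3·7H2O, MeOH, −78 °C
Reagents that add atoms: none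
Why: Luche 1,2-reduction of the enone delivers hydride from the convex face, anti to the concave C3 isopropyl group, which gives the 4S alcohol (1,3-anti to the C3 hydroxyl) and leaves the acetate intact at low temperature.

**Step 14**
Reactants: 16 4-hydroxybenzoic acid
Product: 18 4-[(tert-butyldimethylsilyl)oxy]benzoic acid, via bis-silylated ester 17 (not isolated)
Conditions: TBSCl (2.5 equiv), imidazole, DMF, rt; then AcOH/THF/H2O, rt
Reagents that add atoms: tert-butyldimethylsilyl chloride, CC(C)(C)[Si](C)(C)Cl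
Why: Silylation of both acidic hydroxyls followed by selective hydrolysis of the much more labile silyl ester leaves the phenol protected as its silyl ether.

**Step 15**
Reactants: 15 allylic alcohol; 18 4-[(tert-butyldimethylsilyl)oxy]benzoic acid
Product: 19 (2S,3R,3aR,4S,8S,8aS)-2-(acetyloxy)-3-hydroxy-6,8a-dimethyl-3-(propan-2-yl)-8-[(triethylsilyl)oxy]-1,2,3,3a,4,7,8,8a-octahydroazulen-4-yl 4-[(tert-butyldimethylsilyl)oxy]benzoate
Conditions: EDC·HCl, DMAP, CH2Cl2, rt
Reagents that add atoms: none
Why: Steglich esterification acylates the only reactive hydroxyl, the secondary allylic C4–OH (the tertiary C3–OH is inert), with retention of the 4S configuration.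

**Step 16**
Reactants: 19 bis-silyl ether
Product: 20 (2S,3R,3aR,4S,8S,8aS)-2-(acetyloxy)-3,8-dihydroxy-6,8a-dimethyl-3-(propan-2-yl)-1,2,3,3a,4,7,8,8a-octahydroazulen-4-yl 4-hydroxybenzoate (CNP0146780.2)
Conditions: HF·pyridine, pyridine/THF, 0 °C → rt
Reagents that add atoms: none
Why: Buffered fluoride desilylation removes the aryl and the C8 silyl ethers together and leaves the acetate, the allylic aryl ester and all six stereocentres untouched.

**Compound list**
1 | 3-methylcyclopent-2-en-1-one | CC1=CC(=O)CC1 | starting material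
2 | vinylene carbonate (1,3-dioxol-2-one) | O=C1OC=CO1 | starting material
3 | (1S,2R,6S,7R)-1-methyl-3,5-dioxatricyclo[5.3.0.0^2,6]decane-4,8-dione | O=C1CC[C@@]2(C)[C@@H]1[C@@H]3OC(=O)O[C@H]23 | intermediate
4 | (1S,2R,6S,7R)-1-methyl-4-oxo-3,5-dioxatricyclo[5.3.0.0^2,6]dec-8-en-8-yl trifluoromethanesulfonate | O=S(=O)(OC1=CC[C@@]2(C)[C@@H]1[C@@H]3OC(=O)O[C@H]23)C(F)(F)F | intermediate
5 | (1S,2R,6S,7R)-1-methyl-8-(propan-2-yl)-3,5-dioxatricyclo[5.3.0.0^2,6]dec-8-en-4-one | CC(C)C1=CC[C@@]2(C)[C@@H]1[C@@H]3OC(=O)O[C@H]23 | intermediate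
6 | (1R,5S,6R,7S)-5-methyl-2-(propan-2-yl)bicyclo[3.2.0]hept-2-ene-6,7-diol | CC(C)C1=CC[C@@]2(C)[C@@H]1[C@H](O)[C@@H]2O | intermediate
7 | (1S,2R)-1-methyl-3-(propan-2-yl)cyclopent-3-ene-1,2-dicarbaldehyde | CC(C)C1=CC[C@](C)(C=O)[C@@H]1C=O | intermediate
8 | (3aR,6aS)-3-ethenyl-6a-methyl-4-(propan-2-yl)-3,3a,6,6a-tetrahydro-1H-cyclopenta[c]furan-1-ol (mixture at C1 and C3) | CC(C)C1=CC[C@@]2(C)[C@@H]1C(C=C)OC2O | intermediate
9 | (1S)-1-[(1S,2R)-2-(1-hydroxyprop-2-en-1-yl)-1-methyl-3-(propan-2-yl)cyclopent-3-en-1-yl]-3-methylbut-3-en-1-ol (allylic carbinol epimers) | CC(C)C1=CC[C@](C)([C@@H](O)CC(C)=C)[C@@H]1C(O)C=C | intermediate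
10 | (3aR,8S,8aS)-6,8a-dimethyl-3-(propan-2-yl)-1,3a,4,7,8,8a-hexahydroazulene-4,8-diol (C4 epimers) | CC(C)C1=CC[C@]2(C)[C@@H](O)CC(C)=CC(O)[C@H]12 | intermediate
11 | (3aR,8S,8aS)-8-hydroxy-6,8a-dimethyl-3-(propan-2-yl)-3a,7,8,8a-tetrahydroazulen-4(1H)-one | CC(C)C1=CC[C@]2(C)[C@@H](O)CC(C)=CC(=O)[C@H]12 | intermediate
12 | (3aR,8S,8aS)-6,8a-dimethyl-3-(propan-2-yl)-8-[(triethylsilyl)oxy]-3a,7,8,8a-tetrahydroazulen-4(1H)-one | CC(C)C1=CC[C@]2(C)[C@@H](O[Si](CC)(CC)CC)CC(C)=CC(=O)[C@H]12 | intermediate
13 | (2S,3R,3aS,8S,8aS)-2,3-dihydroxy-6,8a-dimethyl-3-(propan-2-yl)-8-[(triethylsilyl)oxy]-2,3,3a,7,8,8a-hexahydroazulen-4(1H)-one | O[C@H]1C[C@]2(C)[C@@H](O[Si](CC)(CC)CC)CC(C)=CC(=O)[C@@H]2[C@]1(O)C(C)C | intermediate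
14 | (2S,3R,3aS,8S,8aS)-3-hydroxy-6,8a-dimethyl-4-oxo-3-(propan-2-yl)-8-[(triethylsilyl)oxy]-1,2,3,3a,4,7,8,8a-octahydroazulen-2-yl acetate | CC(=O)O[C@H]1C[C@]2(C)[C@@H](O[Si](CC)(CC)CC)CC(C)=CC(=O)[C@@H]2[C@]1(O)C(C)C | intermediate
15 | (2S,3R,3aR,4S,8S,8aS)-3,4-dihydroxy-6,8a-dimethyl-3-(propan-2-yl)-8-[(triethylsilyl)oxy]-1,2,3,3a,4,7,8,8a-octahydroazulen-2-yl acetate | CC(=O)O[C@H]1C[C@]2(C)[C@@H](O[Si](CC)(CC)CC)CC(C)=C[C@H](O)[C@@H]2[C@]1(O)C(C)C | intermediate
16 | 4-hydroxybenzoic acid | OC(=O)c1ccc(O)cc1 | starting material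
17 | tert-butyldimethylsilyl 4-[(tert-butyldimethylsilyl)oxy]benzoate | CC(C)(C)[Si](C)(C)OC(=O)c1ccc(O[Si](C)(C)C(C)(C)C)cc1 | intermediate
18 | 4-[(tert-butyldimethylsilyl)oxy]benzoic acid | CC(C)(C)[Si](C)(C)Oc1ccc(cc1)C(O)=O | intermediate
19 | (2S,3R,3aR,4S,8S,8aS)-2-(acetyloxy)-3-hydroxy-6,8a-dimethyl-3-(propan-2-yl)-8-[(triethylsilyl)oxy]-1,2,3,3a,4,7,8,8a-octahydroazulen-4-yl 4-[(tert-butyldimethylsilyl)oxy]benzoate | CC(=O)O[C@H]1C[C@]2(C)[C@@H](O[Si](CC)(CC)CC)CC(C)=C[C@H](OC(=O)c3ccc(O[Si](C)(C)C(C)(C)C)cc3)[C@@H]2[C@]1(O)C(C)C | intermediate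
20 | (2S,3R,3aR,4S,8S,8aS)-2-(acetyloxy)-3,8-dihydroxy-6,8a-dimethyl-3-(propan-2-yl)-1,2,3,3a,4,7,8,8a-octahydroazulen-4-yl 4-hydroxybenzoate | CC(=O)O[C@H]1C[C@]2(C)[C@@H](O)CC(C)=C[C@H](OC(=O)c3ccc(O)cc3)[C@@H]2[C@]1(O)C(C)C | target

**Step count and risk**
Total step count: 16. Longest linear sequence: 15 steps (steps 1–13, 15 and 16).

The three steps most likely to fail:

Step 1 (the proposed photocycloaddition; conversion or enantioselectivity may be poor for a cyclopentenone with an electron-poor alkene). The fallback sets out from 1 and 2 and comes back at 3. Acetone-sensitised irradiation of 1 with excess 2 through Pyrex, a known enone–alkene [2+2] photocycloaddition, gives the racemic keto carbonate F1. Its enantiomers are separated by preparative chromatography on a chiral stationary phase, and the (1S,2R,6S,7R)-enantiomer, identical with 3, is carried on. The route then rests on resolution instead of asymmetric catalysis.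

Step 6 (mono-addition to the dialdehyde; attack at the wrong aldehyde, double addition, or epimerisation at C3a). The fallback sets out from 7 and comes back at 11, and it distinguishes the two carbons by oxidation level instead of by a chemoselective Grignard addition. NaBH4 reduces 7 to the cis-bis(hydroxymethyl) compound F2. TEMPO with PhI(OAc)2 oxidises the unhindered CH2OH and carries the lactol on to the γ-lactone F3, whose carbonyl is on the C3a side. Reduction with iBu2AlH at −78 °C gives the lactol F4, and excess vinylmagnesium bromide opens it to the vinyl diol F5. Dess–Martin periodinane oxidises both hydroxyls to the keto aldehyde F6. The same (−)-B-(2-methylallyl)diisopinocampheylborane, with ethanolamine work-up, adds to the free neopentyl aldehyde and gives the hydroxy enone F7. Ring-closing metathesis with the second-generation Hoveyda–Grubbs catalyst RuCl2(=CH-2-(iPrO)C6H4)(H2IMes) then delivers 11, which also bypasses the lactol allylation.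

Step 7 (reagent-controlled methallylation of a lactol; slow ring opening or protonolysis of the borane). The fallback sets out from 8 and comes back at 9, and it sets C8 by ketone reduction instead of aldehyde allylation. Oxidation of 8 with TEMPO and PhI(OAc)2 gives the γ-lactone F8. One equivalent of 2-methylallylmagnesium chloride at −78 °C opens the hindered lactone to the hydroxy ketone F9. Corey–Bakshi–Shibata reduction with the (R)-methyl oxazaborolidine and catecholborane, which avoids hydroboration of the alkenes, gives the 8S alcohol 9.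

**Further compounds**
F1 | step 1 | racemic 1-methyl-3,5-dioxatricyclo[5.3.0.0^2,6]decane-4,8-dione (cis-anti-cis, racemate of 3) | O=C1CCC2(C)C1C1OC(=O)OC12
F2 | step 6 | [(1S,2R)-1-methyl-3-(propan-2-yl)cyclopent-3-ene-1,2-diyl]dimethanol | CC(C)C1=CC[C@](C)(CO)[C@@H]1CO
F3 | step 6 | (3aS,6aR)-3a-methyl-6-(propan-2-yl)-3,3a,4,6a-tetrahydro-1H-cyclopenta[c]furan-1-one | CC(C)C1=CC[C@@]2(C)[C@@H]1C(=O)OC2
F4 | step 6 | (3aS,6aR)-3a-methyl-6-(propan-2-yl)-3,3a,4,6a-tetrahydro-1H-cyclopenta[c]furan-1-ol (anomers) | CC(C)C1=CC[C@@]2(C)[C@@H]1C(O)OC2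
F5 | step 6 | 1-[(1R,5S)-5-(hydroxymethyl)-5-methyl-2-(propan-2-yl)cyclopent-2-en-1-yl]prop-2-en-1-ol (carbinol epimers) | CC(C)C1=CC[C@](C)(CO)[C@@H]1C(O)C=C
F6 | step 6 | (1S,2R)-1-methyl-2-(prop-2-enoyl)-3-(propan-2-yl)cyclopent-3-ene-1-carbaldehyde | CC(C)C1=CC[C@](C)(C=O)[C@@H]1C(=O)C=C
F7 | step 6 | 1-[(1R,5S)-5-[(1S)-1-hydroxy-3-methylbut-3-en-1-yl]-5-methyl-2-(propan-2-yl)cyclopent-2-en-1-yl]prop-2-en-1-one | CC(C)C1=CC[C@](C)([C@@H](O)CC(C)=C)[C@@H]1C(=O)C=C
F8 | step 7 | (3aR,6aS)-3-ethenyl-6a-methyl-4-(propan-2-yl)-3,3a,6,6a-tetrahydro-1H-cyclopenta[c]furan-1-one (C3 epimers) | CC(C)C1=CC[C@@]2(C)[C@@H]1C(C=C)OC2=O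
F9 | step 7 | 1-[(1S,2R)-2-(1-hydroxyprop-2-en-1-yl)-1-methyl-3-(propan-2-yl)cyclopent-3-en-1-yl]-3-methylbut-3-en-1-one (carbinol epimers) | CC(C)C1=CC[C@](C)(C(=O)CC(C)=C)[C@@H]1C(O)C=C
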